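**Assumption:** the target has no stereocentres, so "single enantiomer" is taken to mean the single (2E,6E) geometric isomer; both E-olefins are carried unchanged from (2E,6E)-farnesol.

## Retrosynthetic overview

1. Target ⇐ acetylation of the tertiary alcohol of the phthalide (last step); the phthalide lactone is the only ring formed, by reductive lactonisation of an o-formyl benzoate. The benzene ring comes intact from methyl gallate.
2. o-Formyl benzoate ⇐ para-selective O-methylation ⇐ key step: desymmetrising mono-ortho-formylation of the mirror-symmetric methyl 4-O-alkylgallate. The new CHO supplies the lactone CH2 carbon and makes the two identical phenols different (one H-bonded ortho, one para and acidic).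
3. Symmetric gallate ether ⇐ para-selective Mitsunobu of methyl gallate with the chain diol.
4. Chain diol ⇐ terminal-selective Markovnikov hydration of (2E,6E)-farnesol.

## Route

**Step 1**
Reactants: 1, (2E,6E)-farnesol
Product: 2, (2E,6E)-3,7,11-trimethyldodeca-2,6-diene-1,11-diol
Conditions: Hg(OAc)2 (1.0 equiv), THF/H2O 1:1, 0 °C, 30 min; then 3 M NaOH, NaBH4, 0 °C
Reagents that add atoms: water, O
Why: Brown oxymercuration–demercuration (Markovnikov hydration) should favour the distal isopropylidene olefin, since C2=C3 is inductively deactivated by the allylic OH and C6=C7 is more hindered; water opens the mercurinium at the tertiary carbon and NaBH4 replaces Hg by H, leaving both E-olefins untouched (no stereocentre formed; run to partial conversion and recycle 1).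

**Step 2**
Reactants: 2, the diol from step 1; 3, methyl gallate (methyl 3,4,5-trihydroxybenzoate, 2 equiv)
Product: 4, methyl 3,5-dihydroxy-4-{[(2E,6E)-11-hydroxy-3,7,11-trimethyldodeca-2,6-dien-1-yl]oxy}benzoate (mirror-symmetric)
Conditions: PPh3, DIAD, THF, 0 °C → rt
Reagents that add atoms: none
Why: Mitsunobu etherification, in which the betaine deprotonates the most acidic phenol of 3 (the 4-OH, para to the ester, pKa about 8) and that phenoxide displaces the oxyphosphonium of the primary allylic alcohol by SN2 with the 2E geometry retained; the tertiary alcohol cannot be activated and excess 3 suppresses dialkylation.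

**Step 3 (key step)**
Reactants: 4
Product: 5, methyl 2-formyl-3,5-dihydroxy-4-{[(2E,6E)-11-hydroxy-3,7,11-trimethyldodeca-2,6-dien-1-yl]oxy}benzoate
Conditions: anhydrous MgCl2 (3 equiv), Et3N (7 equiv), (CH2O)n (10 equiv), MeCN, 70 °C; cold 5% citric acid work-up
Reagents that add atoms: paraformaldehyde, C=O
Why: Casnati–Skattebøl magnesium-phenoxide-directed ortho-formylation (CH2O delivered within the Mg chelate, then Oppenauer-type oxidation by a second CH2O) can only attack the two equivalent C2/C6 positions, and after the first formylation the Mg–salicylaldehyde chelate and the now para-acyl phenoxide deactivate the ring, so it should stop at the mono-aldehyde and break the symmetry.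

**Step 4**
Reactants: 5
Product: 6, methyl 2-formyl-3-hydroxy-4-{[(2E,6E)-11-hydroxy-3,7,11-trimethyldodeca-2,6-dien-1-yl]oxy}-5-methoxybenzoate
Conditions: MeI (1.2 equiv), KHCO3 (1.5 equiv), DMF, rt
Reagents that add atoms: iodomethane, CI
Why: Regioselective Williamson O-methylation as in 2,4-dihydroxybenzaldehyde: the 5-OH is para to CHO (most acidic, not H-bonded) and is alkylated, whereas the 3-OH is locked in the six-membered H-bond to the ortho-CHO and is flanked on both sides; the tertiary alcohol is inert to MeI/bicarbonate.

**Step 5**
Reactants: 6
Product: 7, 4-hydroxy-5-{[(2E,6E)-11-hydroxy-3,7,11-trimethyldodeca-2,6-dien-1-yl]oxy}-6-methoxyisobenzofuran-1(3H)-one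
Conditions: NaBH4 (1.2 equiv), THF/MeOH 4:1, 0 °C; 5% citric acid work-up
Reagents that add atoms: none
Why: Chemoselective borohydride reduction of the aryl aldehyde, followed by spontaneous 5-exo-trig lactonisation of the benzylic alkoxide onto the ortho methyl ester (loss of MeOH), gives the phthalide with the free OH next to the lactone CH2; aryl allyl ether and olefins are untouched.

**Step 6**
Reactants: 7
Product: 8, Farnesylemefuranone F, (6E,10E)-12-[(4-hydroxy-6-methoxy-1-oxo-1,3-dihydroisobenzofuran-5-yl)oxy]-2,6,10-trimethyldodeca-6,10-dien-2-yl acetate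
Conditions: Ac2O (6 equiv), Et3N, DMAP (0.5 equiv), CH2Cl2, rt, 24 h; then MeOH, K2CO3, 0 °C, 20 min (same pot); NH4Cl work-up
Reagents that add atoms: acetic anhydride, CC(=O)OC(C)=O
Why: DMAP-catalysed (Steglich-type) acetylation esterifies the hindered tertiary alcohol and, transiently, the phenol; brief carbonate methanolysis then cleaves only the aryl acetate (phenoxide leaving group), while the tertiary alkyl acetate and the lactone survive.

## Compound list

1 | (2E,6E)-farnesol | OC/C=C(\C)CC/C=C(\C)CCC=C(C)C | starting material
2 | (2E,6E)-3,7,11-trimethyldodeca-2,6-diene-1,11-diol | OC/C=C(\C)CC/C=C(\C)CCCC(C)(C)O | intermediate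
3 | methyl gallate | COC(=O)c1cc(O)c(O)c(O)c1 | starting material
4 | methyl 3,5-dihydroxy-4-{[(2E,6E)-11-hydroxy-3,7,11-trimethyldodeca-2,6-dien-1-yl]oxy}benzoate | COC(=O)c1cc(O)c(OC/C=C(\C)CC/C=C(\C)CCCC(C)(C)O)c(O)c1 | intermediate
5 | methyl 2-formyl-3,5-dihydroxy-4-{[(2E,6E)-11-hydroxy-3,7,11-trimethyldodeca-2,6-dien-1-yl]oxy}benzoate | COC(=O)c1cc(O)c(OC/C=C(\C)CC/C=C(\C)CCCC(C)(C)O)c(O)c1C=O | intermediate
6 | methyl 2-formyl-3-hydroxy-4-{[(2E,6E)-11-hydroxy-3,7,11-trimethyldodeca-2,6-dien-1-yl]oxy}-5-methoxybenzoate | COC(=O)c1cc(OC)c(OC/C=C(\C)CC/C=C(\C)CCCC(C)(C)O)c(O)c1C=O | intermediate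
7 | 4-hydroxy-5-{[(2E,6E)-11-hydroxy-3,7,11-trimethyldodeca-2,6-dien-1-yl]oxy}-6-methoxyisobenzofuran-1(3H)-one | COc1cc2c(c(O)c1OC/C=C(\C)CC/C=C(\C)CCCC(C)(C)O)COC2=O | intermediate
8 | Farnesylemefuranone F | COc1cc2c(c(O)c1OC/C=C(\C)CC/C=C(\C)CCCC(C)(C)OC(C)=O)COC2=O | target

## Summary

Total step count: 6 (step 6 is a one-pot, two-stage operation; counted strictly it is 7).
Longest linear sequence: 6 (from farnesol; methyl gallate enters at step 2).

Steps most likely to fail, with fallbacks:

1. **Step 3 (desymmetrising formylation).** The ester-flanked position may react slowly, the intermediate Mg benzyl alkoxide may lactonise before oxidation (giving the undifferentiated 4,6-dihydroxyphthalide), or the Mg-chelated farnesyl ether may be eroded. Fallback: break the symmetry earlier by a different logic. Borate-templated mono-O-methylation of methyl gallate (borax, Me2SO4, aq. NaOH) gives methyl 3-O-methylgallate; Mitsunobu with 2 at the 4-OH and ortho-hydroxymethylation directed by the single remaining phenol then follow, and either the aldehyde or the direct lactone is productive.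

2. **Step 2 (para-selective Mitsunobu on a free pyrogallol).** 3-O- or di-alkylation, or consumption of the reagents by the vicinal OH groups as a cyclic phosphorane, may occur. Fallback: alkylate methyl gallate with commercial (2E,6E)-farnesyl bromide (KHCO3, DMF; para-selective Williamson) and move the terminal hydration to the phthalide stage, where any aryl-mercury formed is reduced back to Ar–H by NaBH4.

3. **Step 1 (site-selective hydration).** Selectivity between C10=C11 and C6=C7 may be only modest, and bis-hydration is possible. Fallback: van Tamelen terminal bromohydrin formation (NBS, aqueous THF) followed by radical debromination (Bu3SnH, AIBN) to the same diol 2.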